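**The questions.** 3 questions stand on the runs in which X turns to Z over L: 2 orders at Thursday's charge, and the share of X left in Wednesday's run at 21 h.

| setting | Thursday's | Monday's | Tuesday's | Wednesday's |
|---|---|---|---|---|
| X | 100 mM | 50.0 mM | 100 mM | 100 mM |
| L | 5.00 mM | 5.00 mM | 15.0 mM | 5.00 mM |
| time |  |  |  | 21 h |

| Thursday's run: time / h | Thursday's run: [X] / mM | Monday's run: time / h | Monday's run: [X] / mM | Tuesday's run: time / h | Tuesday's run: [X] / mM |
|---|---|---|---|---|---|
| 1.1 | 81.8 | 1.1 | 38.0 | 1.1 | 8.8 |
| 2.3 | 73.2 | 2.3 | 31.1 | 2.3 | 1.2 |
| 3.5 | 69.3 | 3.5 | 26.4 | 3.5 | 0 |
| 4.6 | 67.6 | 4.6 | 23.4 | 4.6 | 0 |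
| 5.8 | 66.2 | 5.8 | 21.6 | 5.8 | 0 |
| 6.9 | 65.2 | 6.9 | 19.3 | 6.9 | 0.1 |

(each reading ± 0.3 mM)

- order of the initial rate in [L], near the charge of the Thursday's run, the rate being that where two percent of its X are Z
- order of the initial rate in [X], near the charge of the Thursday's run, the rate being that where two percent of its X are Z (one fixed amount of Z, the same in the runs compared)
- X in the Wednesday's run at 21 h, as a share of the X charged

- Overall: X -> Z, with L as catalyst.
- Constant volume, constant temperature.
- Bound and free are read together.
- An order is taken over about fifteen percent of the charge, up and down.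

**The number.** Tuesday's X falls faster than Thursday's, reading 8.8 mM against 81.8 mM at 1.1 h; its logarithmic fall is 12.1 times Thursday's on 3.00 times the L, so the rate looks roughly second order in L. This reckoning therefore supposes that Z forms as X times L squared, while L is lost as X times L. Dividing the two rates cancels X and time, and integration makes the Z formed proportional to the fall in L squared. Near the stop, the excess of X over its final value falls geometrically in this law, so Thursday's evenly spaced readings at 2.3 h, 4.6 h and 6.9 h give a reading of 63.4% for the share of X left at the stop. Thursday's reach is thus read as 0.366: the share of the X charged that the L charged can turn before it is lost, which is the total turnover number multiplied by L charged over X charged.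

**The test.** In this reckoning, at one temperature, reach goes as L charged squared over X charged. Monday's readings, treated the same way, give 0.707, twice Thursday's, as its halved charge of X on the same L requires. Tuesday's scaled reach is 3.29, above one, and its X reads 0 mM at 3.5 h. The number places the stop but gives no time or order. Wednesday's run repeats Thursday's charge, so this reckoning leaves 63.4% of its X at 21 h.

**The forecast.** The forecast gives orders of 2 in L (1.6 to 2.4) and 0.55 in X (0.3 to 0.85), and 62% of Wednesday's X (58% to 64%), holding that “activity depends on the amount of Z made, not on time”. Its share of X is lower than this reckoning's 63.4%.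

**The result.** The orders are 2.1 in L and 0.74 in X, and Wednesday's X stands at 64.9%.

    L + X ⇌ LX, settled at all times (1.600 M⁻¹)
    LX + L → Z + 2 L (8496 M⁻¹ h⁻¹)
    L + X → Gu + X (4.284 M⁻¹ h⁻¹)

That share means a reach of 35.1% in Wednesday's run. Monday's read reach of 0.707 exceeds one half, and Monday's flask turns half of its X by 4.02 h. Wednesday's X stops through the loss of L to Gu: with that path taken away, the same run stands at 0.117% at 21 h.

The earlier runs and the new flask were generated by integration with made-up constants; the scatter is artificial.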